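0.249 h⁻¹ early against 0.0609 h⁻¹ late: these are the fractions of the charge per hour that target gains in the oak run, as read from its readings, and the late gain is less than the early one. This bend is what you should watch.

| flask | substrate | temperature | remark | time |
|---|---|---|---|---|
| larch | 0.16 M | 25 °C | run made earlier |  |
| oak | 0.36 M | 58 °C | run made earlier |  |
| Sunday's | 0.24 M | 30 °C |  | 6.0 h |
| Saturday's | 0.24 M | 50 °C |  | 6.0 h |
| Monday's | 0.24 M | 10 °C |  | 6.0 h |
| Friday's | 0.24 M | 70 °C |  | 6.0 h |

larch run (percent of the substrate charged): time / h: target / % = 0.417: 1.4; 1.00: 0.4; 2.00: 0.9; 3.00: 0.7; 4.00: 1.4; 6.00: 2.5; 8.00: 2.9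

oak run (percent of the substrate charged): time / min: target / % = 8.00: 3.2; 12.0: 6.0; 20.0: 7.4; 30.0: 10.1; 50.0: 13.2; 80.0: 17.5; 120: 20.3

(each reading ± 0.5 percentage points)



1. the best flask by amount of target, in percent of the substrate charged; "all alike" if 1.5 percentage points covers them all (Sunday's / Saturday's / Monday's / Friday's / all alike)
2. amount of target at the end, in percent of the substrate charged, Sunday's
3. amount of target at the end, in percent of the substrate charged, Saturday's
4. amount of target at the end, in percent of the substrate charged, Monday's
5. amount of target at the end, in percent of the substrate charged, Friday's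

Suppose the gain falls in proportion as target builds up. Then the ratio of late to early rate, in which time drops out, places the stop: target averages 16.8% over the late stretch, so the stop lies at 22.2%. This is the ceiling, the fraction of the charge at which, on this supposition, the net gain of target reaches zero. On the same supposition the gap to it shrinks exponentially, with a rise time equal to the ceiling divided by the early rate.

The larch run shows no clear bend within its scatter of 0.5 percentage points, and its last reading gives an early rate of 0.00363 h⁻¹. The charges differ, so I take the step as first-order, and the ratio of the two early rates then gives an apparent activation energy of 105 kJ mol⁻¹. My reckoning for 6.0 h gives 3.97% on Sunday's and 0.228% on Monday's. Saturday's has an early rate of 0.0967 h⁻¹, a rise time of 2.29 h and so 20.5%.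

The weak link is the ceiling away from 58 °C. Friday's reckons to 0.234 h of rise, shorter than Saturday's, but it runs 6.0 h in all at a temperature above both earlier runs, while the last reading of the oak run stands at 2 h. So I do not trust 22.2% for Friday's, which carries the ceiling over unchanged, and I commit to Saturday's as best.

The forecast, from the same runs, gave 4.5%, 21%, 0.4% and 20% for Sunday's, Saturday's, Monday's and Friday's and chose Saturday's, since “exothermic equilibrium or target loss would penalise Friday's”; its Sunday's and Monday's stand above mine, its Friday's below.

The flasks give 3.96%, 24.3%, 0.234% and 8.66% in that order, and Saturday's is best.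

    2 substrate → self-condensation product (k = 7.80 × 10⁻⁴ M⁻¹ s⁻¹, Ea = 71.0 kJ mol⁻¹)
    substrate ⇌ isomer of the product (K = 0.370, k = 6.30 × 10⁻⁵ s⁻¹, Ea = 113 kJ mol⁻¹, ΔH = 2.00 kJ mol⁻¹)
    target → over-reaction product (k = 6.70 × 10⁻⁶ s⁻¹, Ea = 108 kJ mol⁻¹)
    substrate ⇌ target (K = 0.570, k = 2.90 × 10⁻⁴ s⁻¹, Ea = 106 kJ mol⁻¹, ΔH = −55.0 kJ mol⁻¹)
    (constants at 70 °C)

Friday's ends below the ceiling of 22.2% read in the oak run, and Saturday's above it. At the end of Friday's, target over substrate stands at 0.597 beside an equilibrium constant of 0.570 for substrate to target, with substrate down from 20.9% to 14.5% and target from 13.0% to 8.66% since 3.00 h. For the neighbour of Monday's at 35 °C, the early rate is 0.0144 h⁻¹, and with the ceiling that gives 7.14%; the computed flask holds 7.12%.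

The numbers in the tables are simulated for an exercise; the scatter is artificial.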